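**Time first.** Time is what I must choose here. Spring is this very flask followed so far, and summer is the earlier run with twice the charge.

the same everywhere: gas phase 35 mM (held); catalyst 16 mol%
- spring: starting material 0.20 M; the very flask that is asked about, followed so far
- summer: starting material 0.40 M; run made earlier
- flask: starting material 0.20 M; time 8.0 min

| spring: time / min | spring: target / % | summer: time / min | summer: target / % |
|---|---|---|---|
| 0.667 | 12.8 | 0.667 | 16.0 |
| 0.833 | 16.4 | 1.00 | 22.4 |
| 1.00 | 18.8 | 1.50 | 27.9 |
| 1.33 | 23.0 | 2.50 | 32.4 |
| 2.00 | 26.7 | 4.00 | 30.9 |
| 2.50 | 27.0 | 5.00 | 26.6 |
| 3.00 | 28.0 | 8.00 | 13.7 |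

(readings scatter by 0.3 percentage points)

- what was read earlier has a scatter of 0.3 percentage points, one standard deviation
- at the start none of the gas phase is in solution
- a reading or a percentage of target counts all its forms, free or not

- when, up to 8.0 min, the flask holds most target
- the amount of target, in percent of the starting material charged, at that time
- the first time at which target reaches 20%, in the same percent, in min

**Target balance.** In fractions of the charge, I write target P as dP/dt = a·A − b·P, where A is starting material, a the make constant and b the loss constant. Target turns where a·A = b·P.

**First pass.** Summer's fall from 5.00 min to 8.00 min gives b = 0.221 min⁻¹. Spring's early net gain is 0.180 min⁻¹ around a level of 15.8%. Taking A as the rest of the charge, a = 0.255 min⁻¹. That puts spring's peak at 4.20 min, later than 3.00 min, where spring has nearly stopped rising.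

**Weak link.** The weak link is b: summer may still be making target during its fall, so that value is a floor. I reforge it from spring, nearly flat at 28.0%. With A = exp(−a·t), the balance gives b = 0.424 min⁻¹, and the early slope then gives a = 0.294 min⁻¹. So R = 0.692, the make constant over the loss constant, a selectivity factor: target rises while P/A lies below R and falls above it. The peak, ln(b/a)/(b−a), comes at 2.82 min. I commit to that time, to about the 28.0% read there, and to 1.09 min for the crossing, interpolated.

**The forecast.** The forecast, later than my turn, gives 3.4 min, 28.3% and 1.09 min, and says: “The later time is less certain because the maximum is flat.”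

**The result.** The flask gives 2.75 min, 28.0% and 1.10 min.

    catalyst + target ⇌ idle complex (K = 5.90 L mol⁻¹, k = 0.0890 L mol⁻¹ s⁻¹)
    target → over-reaction product (k = 0.00890 s⁻¹)
    starting material + dissolved gas + catalyst → catalyst + target (k = 6.10 L² mol⁻² s⁻¹)
    gas phase ⇌ dissolved gas, rate k4*(csat - [dissolved gas]) (kL = 0.110 s⁻¹)

**Why it turns.** At 2.75 min the flask holds 28.0% of target against 45.8% of starting material, so P/A is 0.611, a little under R. Without the step from target to over-reaction product the flask's peak goes from 28.0% to 85.6%. For the same recipe at 0.50 M I have no R of its own, so I hold that neighbour against the R from spring, unscaled, as a rough yardstick. That neighbour peaks at 33.6% and falls, ending with 14.6% of target, bound form counted, over 2.2% of starting material, a P/A of 6.64, above that R of 0.692.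

(The readings were computed for substances that don't exist; scatter was added.)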